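Saturday's flask is to be read at 33 min, and the question is what that time buys. With 0.00190 M of catalyst it stands at 3.76 M·s of catalyst-time, which I define as c(catalyst) charged times the time run.

| setting | Tuesday's | Sunday's | Wednesday's | Friday's | Saturday's |
|---|---|---|---|---|---|
| substrate | 0.150 M | 0.0750 M | 0.150 M | 0.220 M | 0.150 M |
| reagent | 0.120 M | 0.0450 M | 0.120 M | 0.120 M | 0.120 M |
| catalyst | 3.00 × 10⁻⁴ M | 3.00 × 10⁻⁴ M | 6.00 × 10⁻⁴ M | 3.00 × 10⁻⁴ M | 0.00190 M |
| time |  |  |  |  | 33 min |

- Tuesday's run (time / min: [product] / M): 2.5: 0.0194; 7.6: 0.0442; 15: 0.0694; 23: 0.0905; 33: 0.1045
- Sunday's run (time / min: [product] / M): 2.5: 0.0097; 7.6: 0.0231; 15: 0.0348; 23: 0.0424; 33: 0.0446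
- Wednesday's run (time / min: [product] / M): 2.5: 0.0298; 7.6: 0.0686; 15: 0.1002; 23: 0.1179; 33: 0.1206
- Friday's run (time / min: [product] / M): 2.5: 0.0238; 7.6: 0.0596; 15: 0.0930; 23: 0.1157; 33: 0.1192

(scatter of a reading: 0.001 M)

- the power of [catalyst] that the first rate follows, about the charge of the Tuesday's run; measure it at two percent of substrate made into product
- the power of [reagent] that the first rate follows, about the charge of the Tuesday's run; measure it at two percent of substrate made into product
- the Sunday's run starts with 0.0750 M less of substrate and of reagent than the Tuesday's run, and with no product. Compared where both hold the same amount of substrate, once fifteen percent of what the Sunday's run was charged with has turned into product, is the Sunday's run faster, slower or alike (within a tenth)?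
- product in the Saturday's run at 33 min, as a share of the substrate charged

- Overall: substrate + reagent -> product, with catalyst as catalyst.
- Constant volume, constant temperature.
- A reading of a species includes what of it is bound.
- An order is taken over about fifteen percent of the charge, up and down.

My first estimate is that catalyst-time works as a clock. Tuesday's flask at 15 min and Wednesday's at 7.6 min stand at 0.270 M·s and 0.274 M·s. They read 0.0694 M and 0.0686 M of product, a gap smaller than the scatter of 0.001 M. Wednesday's flask reaches that product in a time shorter by a factor of 1.97, with 2.00 times the catalyst, so I commit to a power of catalyst of about 0.981.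

But a clock can be held back. Sunday's flask gains 0.00263 M min⁻¹ between 2.5 min and 7.6 min, at a mean c(substrate) of 0.0586 M. Tuesday's gains 0.00264 M min⁻¹ between 15 min and 23 min, at 0.0701 M. Per unit of substrate, Sunday's flask is faster than Tuesday's, by a reading of 1.19, so that is my answer on the comparison. My objection is that this ratio assumes a rate in proportion to c(substrate), so I test that on Friday's flask next.

Reagent barely shows in the rate. Between 2.5 min and 7.6 min, Friday's flask gains 1.44 times what Tuesday's gains, with 1.47 times the substrate and the same reagent. At 2.5 min, Sunday's flask reads 0.500 of Tuesday's product, with substrate at 0.500 and reagent at 0.375 of Tuesday's charge, though each reading carries a scatter of 0.001 M. I take a power of reagent near zero.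

Reagent shows at the end instead. At 33 min, Sunday's, Wednesday's and Friday's flasks read 0.0446 M, 0.1206 M and 0.1192 M, against reagent charges of 0.0450 M, 0.120 M and 0.120 M, while Friday's still holds 0.101 M of substrate. Reagent is the limiting reagent, and control changes hands at a crossing catalyst-time. Tuesday's flask at 0.594 M·s reads 0.1045 M, still short of its reagent charge, and Wednesday's has reached it by 1.19 M·s. Saturday's catalyst-time is 3.16 times Wednesday's, which puts its crossing by about 10.4 min.

The objection is that Wednesday's flask holds 2.00 times Tuesday's catalyst, while Saturday's holds 6.33 times. Yet with a power of 0.5, Wednesday's 33 min shrinks to 18.5 min, still earlier than the reading. So I expect 80.0 % of the substrate charged.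

The forecast gives 80 %, because “so reagent limits product to 0.12 M”, with Sunday faster and a reagent power of 0.15, but its catalyst power of 0.65 is lower than mine.

The flask gives 80.0 %, a catalyst power of 1.0, a reagent power of 0.095, and Sunday faster.

    catalyst + substrate → catalyst-substrate complex (185.4 L mol⁻¹ min⁻¹)
    catalyst-substrate complex + reagent → product + catalyst (2262 L mol⁻¹ min⁻¹)
    catalyst + product ⇌ catalyst-product complex, settled at all times (5.270 L mol⁻¹)

Parking catalyst with product as catalyst-product complex does not change Saturday's share. Saturday's 3.76 M·s stands past the crossing that Wednesday's flask had reached by 1.19 M·s. On Sunday's flask, a quarter of the substrate charged is made at a catalyst-time of 0.112 M·s, and on Tuesday's at 0.113 M·s.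

(The data were computed with made-up constants, noise included.)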